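**Retrosynthetic overview**

- The strategy rests on the acyclic chain C9–C8–C8′–C9′: it is 1,4-dioxygenated, and each inner carbon carries one arylmethyl group (C7–ring A on C8, C7′–ring B on C8′). This is the pattern of a 5-alkoxybutenolide that has taken a nucleophile at its β-carbon and an electrophile at its α-carbon.
- Benzoates and phenols are unmasked last. The diol comes from hydride opening of a 5-menthyloxybutanolide (lactone C=O = C9, acetal carbon = C9′). The C7′ methylene comes from a 1,3-dithiane.
- Key disconnections are C7′–C8′ (conjugate addition of the lithiated ring-B aryl dithiane) and C7–C8 (benzylation of the resulting enolate with the ring-A benzyl bromide), both on (5R)-5-menthyloxyfuran-2(5H)-one in one flask.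
- Ring order: all four benzene rings are bought. The butenolide acetal and the dithiane are auxiliary rings made before the key step and destroyed after it. The key step closes no ring.

Key step: step 6

Remark: lignan locants are used (C7–C9 on the ring-A half, C7′–C9′ on the ring-B half). Read from the SMILES, the target is the (8R,8′R) isomer, i.e. (2R,3R) on the butane chain. "Menthyl" means (1R,2S,5R)-2-isopropyl-5-methylcyclohexyl throughout.

**Route**

Step 1
Reactants: 1 furfural
Product: 2 5-hydroxyfuran-2(5H)-one (racemic hemiacetal)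
Conditions: O2, hν (visible), rose bengal (C20H2Cl4I4Na2O5, cat.), MeOH, 20 °C
Reagents that add atoms: oxygen, O=O
Why: Dye-sensitised singlet-oxygen [4+2] cycloaddition to the furan gives an endoperoxide whose methanol hemiacetal fragments with loss of the formyl carbon as methyl formate (photo-oxygenation of furfural), which should leave the hydroxybutenolide.

Step 2
Reactants: 2 5-hydroxyfuran-2(5H)-one; 3 (1R,2S,5R)-menthol
Product: 4 (5R)-5-[(1R,2S,5R)-menthyloxy]furan-2(5H)-one
Conditions: p-toluenesulfonic acid monohydrate (cat.), toluene, reflux, Dean–Stark; crystallisation from petroleum ether, −20 °C (mother liquor re-equilibrated with the acid and recrystallised)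
Reagents that add atoms: none
Why: Acid-catalysed acetalisation (pseudo-ester formation) of the hemiacetal with menthol should give both C5 epimers, which interconvert under acid; the 5R epimer is expected to crystallise, so C5 is fixed by crystallisation with the menthyl group as the resolving element.

Step 3
Reactants: 5 4-benzyloxy-3-methoxybenzaldehyde
Product: 6 2-(4-benzyloxy-3-methoxyphenyl)-1,3-dithiane
Conditions: HS(CH2)3SH (1.1 equiv), BF3·OEt2 (0.2 equiv), CH2Cl2, 0 °C → rt
Reagents that add atoms: propane-1,3-dithiol, SCCCS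
Why: Lewis-acid-catalysed dithioacetalisation of an aryl aldehyde; with catalytic BF3·OEt2, near-stoichiometric dithiol and a short cold reaction the aryl benzyl ether should stay intact.

Step 4
Reactants: 7 3-benzyloxy-4-methoxybenzaldehyde
Product: 8 (3-benzyloxy-4-methoxyphenyl)methanol
Conditions: NaBH4, MeOH/THF, 0 °C
Reagents that add atoms: none
Why: Borohydride reduction of an aryl aldehyde to the benzyl alcohol; no other group in 7 is reducible under these conditions.

Step 5
Reactants: 8 (3-benzyloxy-4-methoxyphenyl)methanol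
Product: 9 3-benzyloxy-4-methoxybenzyl bromide
Conditions: PBr3 (0.4 equiv), Et2O, 0 °C; used at once
Reagents that add atoms: phosphorus tribromide, BrP(Br)Br
Why: Bromination of an electron-rich benzyl alcohol through its phosphite ester and bromide displacement; the labile bromide is taken into step 6 without storage.

Step 6
Reactants: 6 2-(4-benzyloxy-3-methoxyphenyl)-1,3-dithiane; 4 (5R)-5-[(1R,2S,5R)-menthyloxy]furan-2(5H)-one; 9 3-benzyloxy-4-methoxybenzyl bromide
Product: 12 (3R,4R,5R)-3-(3-benzyloxy-4-methoxybenzyl)-4-[2-(4-benzyloxy-3-methoxyphenyl)-1,3-dithian-2-yl]-5-[(1R,2S,5R)-menthyloxy]dihydrofuran-2(3H)-one, via 2-lithio-2-aryl-1,3-dithiane 10 (not isolated), via lithium lactone enolate 11 (not isolated)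
Conditions: 6, n-BuLi (1.0 equiv), THF, −78 → −30 °C; then 4, −78 °C; then 9, DMPU, −78 °C → rt; aq. NH4Cl
Reagents that add atoms: n-butyllithium, [Li]CCCC (its lithium is carried by 10 and 11 only and leaves as lithium bromide; 12 holds no atom of it)
Why: n-BuLi removes the doubly sulfur-stabilised benzylic proton of 6 to give the acyl-anion equivalent 10, which as a soft, hindered carbanion adds 1,4 to butenolide 4 at C4 (the future C8′), forming the C7′–C8′ bond and the lithium enolate 11; SN2 benzylation of 11 at C3 (the future C8) by the 4-methoxy-activated benzyl bromide 9 then forms the C7–C8 bond. The closest known reaction type is the tandem conjugate addition–enolate alkylation of lithiated 2-aryl-1,3-dithianes on 5-alkoxyfuran-2(5H)-ones. No ring is closed. C8′ is set by the (5R)-menthyloxy group, which shields one face of the planar butenolide so that the carbanion enters anti to it (4,5-trans), and C8 is set by the new quaternary dithianyl substituent, which sends the bromide to the opposite face of the enolate (3,4-trans); with the 5R acetal this is the 3R,4R lactone, which maps onto 8R,8′R. The step needs 1,4- over 1,2-addition (secured by the delocalised aryl dithiane anion and the unhindered β-carbon), C- over O-alkylation and mono-alkylation (lithium enolate, benzylic bromide, DMPU, one equivalent of each partner, a crowded tertiary C3 after the first alkylation), and full consumption of 10 before 9 is added so that the bromide meets only the enolate.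

Step 7
Reactants: 12 (3R,4R,5R)-3-(3-benzyloxy-4-methoxybenzyl)-4-[2-(4-benzyloxy-3-methoxyphenyl)-1,3-dithian-2-yl]-5-menthyloxydihydrofuran-2(3H)-one
Product: 13 (2R,3R)-2-(3-benzyloxy-4-methoxybenzyl)-3-[2-(4-benzyloxy-3-methoxyphenyl)-1,3-dithian-2-yl]butane-1,4-diol
Conditions: LiAlH4, THF, 0 °C → rt; H2O, aq. NaOH work-up
Reagents that add atoms: none
Why: Hydride reduction of the acyloxy acetal: opening of the lactone releases a hemiacetal alkoxide that expels menthoxide, and both aldehyde-level carbons (C9 and C9′) are reduced to CH2OH; the transient aldehydes are reduced faster than they enolise, so C8 and C8′ should keep their configuration.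

Step 8
Reactants: 13 (2R,3R)-2-(3-benzyloxy-4-methoxybenzyl)-3-[2-(4-benzyloxy-3-methoxyphenyl)-1,3-dithian-2-yl]butane-1,4-diol
Product: 14 (2R,3R)-2-(3-benzyloxy-4-methoxybenzyl)-3-(4-benzyloxy-3-methoxybenzyl)butane-1,4-diol
Conditions: NiCl2·6H2O (10 equiv), NaBH4 (30 equiv), MeOH/THF, 0 °C → rt
Reagents that add atoms: none
Why: Reductive desulfurisation of the benzylic dithiane by nickel boride generated in situ replaces both C–S bonds by C–H to give the C7′ methylene; aryl benzyl ethers and free hydroxyl groups are expected to tolerate this reagent, and no stereocentre is touched.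

Step 9
Reactants: 14 (2R,3R)-2-(3-benzyloxy-4-methoxybenzyl)-3-(4-benzyloxy-3-methoxybenzyl)butane-1,4-diol
Product: 15 (2R,3R)-2-(3-benzyloxy-4-methoxybenzyl)-3-(4-benzyloxy-3-methoxybenzyl)butane-1,4-diyl dibenzoate
Conditions: BzCl (2.5 equiv), pyridine, 4-(dimethylamino)pyridine (cat.), CH2Cl2, 0 °C → rt
Reagents that add atoms: benzoyl chloride, O=C(Cl)c1ccccc1
Why: Nucleophile-catalysed acylation of the two primary alcohols; both phenols are still benzyl ethers, so only the C9 and C9′ hydroxyl groups can be benzoylated.

Step 10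
Reactants: 15 (2R,3R)-2-(3-benzyloxy-4-methoxybenzyl)-3-(4-benzyloxy-3-methoxybenzyl)butane-1,4-diyl dibenzoate
Product: 16 (2R,3R)-2-(3-hydroxy-4-methoxybenzyl)-3-(4-hydroxy-3-methoxybenzyl)butane-1,4-diyl dibenzoate (CNP0306197.1)
Conditions: H2 (1 atm), Pd/C (10%), EtOAc/EtOH, rt
Reagents that add atoms: none
Why: Palladium-catalysed hydrogenolysis of the two aryl benzyl ethers; the benzoates are esters of non-benzylic primary alcohols and the C7/C7′ methylenes carry no heteroatom, so nothing else should be cleaved and the stereocentres are untouched.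

**Compound list**

1 | furfural | O=Cc1ccco1 | starting material
2 | 5-hydroxyfuran-2(5H)-one (racemic) | O=C1C=CC(O)O1 | intermediate
3 | (1R,2S,5R)-menthol | O[C@@H]1C[C@H](C)CC[C@H]1C(C)C | starting material
4 | (5R)-5-[(1R,2S,5R)-menthyloxy]furan-2(5H)-one | O=C1C=C[C@H](O[C@@H]2C[C@H](C)CC[C@H]2C(C)C)O1 | intermediate
5 | 4-benzyloxy-3-methoxybenzaldehyde | COc1cc(C=O)ccc1OCc1ccccc1 | starting material
6 | 2-(4-benzyloxy-3-methoxyphenyl)-1,3-dithiane | COc1cc(C2SCCCS2)ccc1OCc1ccccc1 | intermediate
7 | 3-benzyloxy-4-methoxybenzaldehyde | COc1ccc(C=O)cc1OCc1ccccc1 | starting material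
8 | (3-benzyloxy-4-methoxyphenyl)methanol | COc1ccc(CO)cc1OCc1ccccc1 | intermediate
9 | 3-benzyloxy-4-methoxybenzyl bromide | COc1ccc(CBr)cc1OCc1ccccc1 | intermediate
10 | 2-lithio-2-(4-benzyloxy-3-methoxyphenyl)-1,3-dithiane (not isolated) | COc1cc(C2([Li])SCCCS2)ccc1OCc1ccccc1 | intermediate
11 | lithium enolate of (4R,5R)-4-[2-(4-benzyloxy-3-methoxyphenyl)-1,3-dithian-2-yl]-5-menthyloxydihydrofuran-2(3H)-one (not isolated) | [Li]OC1=C[C@@H](C2(c3ccc(OCc4ccccc4)c(OC)c3)SCCCS2)[C@H](O[C@@H]5C[C@H](C)CC[C@H]5C(C)C)O1 | intermediate
12 | (3R,4R,5R)-3-(3-benzyloxy-4-methoxybenzyl)-4-[2-(4-benzyloxy-3-methoxyphenyl)-1,3-dithian-2-yl]-5-[(1R,2S,5R)-menthyloxy]dihydrofuran-2(3H)-one | COc1ccc(C[C@H]2C(=O)O[C@@H](O[C@@H]3C[C@H](C)CC[C@H]3C(C)C)[C@@H]2C4(c5ccc(OCc6ccccc6)c(OC)c5)SCCCS4)cc1OCc1ccccc1 | intermediate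
13 | (2R,3R)-2-(3-benzyloxy-4-methoxybenzyl)-3-[2-(4-benzyloxy-3-methoxyphenyl)-1,3-dithian-2-yl]butane-1,4-diol | COc1ccc(C[C@@H](CO)[C@H](CO)C2(c3ccc(OCc4ccccc4)c(OC)c3)SCCCS2)cc1OCc1ccccc1 | intermediate
14 | (2R,3R)-2-(3-benzyloxy-4-methoxybenzyl)-3-(4-benzyloxy-3-methoxybenzyl)butane-1,4-diol | COc1ccc(C[C@@H](CO)[C@H](CO)Cc2ccc(OCc3ccccc3)c(OC)c2)cc1OCc1ccccc1 | intermediate
15 | (2R,3R)-2-(3-benzyloxy-4-methoxybenzyl)-3-(4-benzyloxy-3-methoxybenzyl)butane-1,4-diyl dibenzoate | COc1ccc(C[C@@H](COC(=O)c2ccccc2)[C@H](COC(=O)c2ccccc2)Cc2ccc(OCc3ccccc3)c(OC)c2)cc1OCc1ccccc1 | intermediate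
16 | (2R,3R)-2-(3-hydroxy-4-methoxybenzyl)-3-(4-hydroxy-3-methoxybenzyl)butane-1,4-diyl dibenzoate (CNP0306197.1) | COc1ccc(C[C@@H](COC(=O)c2ccccc2)[C@H](COC(=O)c2ccccc2)Cc2ccc(O)c(OC)c2)cc1O | target

**Step count and risks**

Total step count: 10. Longest linear sequence: 7 steps (1, 2, 6, 7, 8, 9, 10 from furfural; equally 4, 5, 6, 7, 8, 9, 10 from aldehyde 7).

Steps most likely to fail, riskiest first:

1. Step 6. The one-flask sequence may stall after the conjugate addition: benzylation of the hindered enolate can be slow, and on warming the enolate may be protonated, O-alkylated or decomposed. Residual carbanion 10 may also consume the bromide, and facial control in either bond formation may be incomplete. The fallback separates the two bond formations. It sets out from 4 and 6: 6 is lithiated as before, 4 is added at −78 °C, and the mixture is quenched cold with aq. NH4Cl. This should give the conjugate adduct (4R,5R)-4-[2-(4-benzyloxy-3-methoxyphenyl)-1,3-dithian-2-yl]-5-[(1R,2S,5R)-menthyloxy]dihydrofuran-2(3H)-one F1, which is purified so that the anti adduct is secured. Its enolate is then regenerated with LiN(SiMe3)2 in THF at −78 °C and benzylated with 9 in the presence of DMPU, trans to the dithianyl group. The route is rejoined at 12.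

2. Step 8. Carbon–sulfur cleavage by nickel boride may stop at the thioether or thiol stage, and the polar diol may be held on the nickel residues. The fallback reorders the end game so that a stronger nickel reagent can be used without concern for the benzyl ethers. It sets out from 13, which is benzoylated first (BzCl, pyridine, 4-(dimethylamino)pyridine, CH2Cl2) to (2R,3R)-2-(3-benzyloxy-4-methoxybenzyl)-3-[2-(4-benzyloxy-3-methoxyphenyl)-1,3-dithian-2-yl]butane-1,4-diyl dibenzoate F2. F2 is then treated with excess Raney nickel (Ni) under H2 in EtOH/THF at reflux, which should remove both sulfur atoms and cleave the aryl benzyl ethers at least in part. Any benzyl ether that survives is finished under the Pd/C conditions of step 10. The route is rejoined at 16.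

3. Step 7. Direct hydride reduction of the acyloxy acetal may stop at lactol or hemiacetal stages, or base-mediated epimerisation next to the transient aldehydes may erode C8 or C8′. The fallback removes the auxiliary before the hydride reduction. It sets out from 12, which is treated with NaBH4 and KOH in aqueous EtOH/THF: hydroxide opens the pseudo-ester, the freed C9′ aldehyde is reduced in situ and menthol is released. Acidification with HCl then closes the γ-lactone (3R,4R)-3-(3-benzyloxy-4-methoxybenzyl)-4-[2-(4-benzyloxy-3-methoxyphenyl)-1,3-dithian-2-yl]dihydrofuran-2(3H)-one F3. LiAlH4 in THF reduces this plain lactone to the diol. The route is rejoined at 13.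

Further compounds
F1 | step 6 | (4R,5R)-4-[2-(4-benzyloxy-3-methoxyphenyl)-1,3-dithian-2-yl]-5-[(1R,2S,5R)-menthyloxy]dihydrofuran-2(3H)-one | O=C1C[C@@H](C2(c3ccc(OCc4ccccc4)c(OC)c3)SCCCS2)[C@H](O[C@@H]5C[C@H](C)CC[C@H]5C(C)C)O1
F2 | step 8 | (2R,3R)-2-(3-benzyloxy-4-methoxybenzyl)-3-[2-(4-benzyloxy-3-methoxyphenyl)-1,3-dithian-2-yl]butane-1,4-diyl dibenzoate | COc1ccc(C[C@@H](COC(=O)c2ccccc2)[C@H](COC(=O)c2ccccc2)C2(c3ccc(OCc4ccccc4)c(OC)c3)SCCCS2)cc1OCc1ccccc1
F3 | step 7 | (3R,4R)-3-(3-benzyloxy-4-methoxybenzyl)-4-[2-(4-benzyloxy-3-methoxyphenyl)-1,3-dithian-2-yl]dihydrofuran-2(3H)-one | COc1ccc(C[C@H]2C(=O)OC[C@@H]2C3(c4ccc(OCc5ccccc5)c(OC)c4)SCCCS3)cc1OCc1ccccc1
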